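The 17-membered ring is closed at the C(sp3)–C(sp2) bond between the outer CH2 of the ethylene bridge on the para-phenylene ring B and C-1 of the catechol ring C, the carbon ortho to the diaryl ether oxygen that leads to ring D. The precursor is an open-chain tetramethyl ether with a vinyl group on ring B and a bromine on that ring C carbon. Anti-Markovnikov hydroboration with 9-BBN reverses the polarity of the vinyl terminus, and an intramolecular B-alkyl Suzuki–Miyaura coupling under high dilution then forms the bond and the macrocycle in one operation. Both diaryl ethers and the second bibenzyl bridge are set beforehand; BBr3 finally frees the four phenols.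

Key step: step 8

Remarks on the chemistry:
- Ring A is the 3,4-dioxygenated 5-aryloxy ring (meta-linked), ring B the para-phenylene ring, ring C the 3,4-dioxygenated 2-aryloxy ring and ring D the ortho-phenylene ring.
- The target has no stereocentre and its SMILES defines no conformational chirality, so no stereochemical issue is treated.
- Alkene 9 is carried on as an E/Z mixture.

Step 1
Reactants: 1 2,3-dimethoxyphenol
Product: 2 6-bromo-2,3-dimethoxyphenol
Conditions: NBS (1.0 equiv), i-Pr2NH (0.1 equiv), CH2Cl2, 0 °C
Reagents that add atoms: N-bromosuccinimide, O=C1CCC(=O)N1Br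
Why: Amine-mediated electrophilic aromatic bromination delivers bromine ortho to the free hydroxyl through a hydrogen-bonded N-bromoamine, and C-6 is also para to the 3-methoxy group, so the 6-bromo isomer should dominate.

Step 2
Reactants: 2 6-bromo-2,3-dimethoxyphenol; 3 2-fluorobenzaldehyde
Product: 4 2-(6-bromo-2,3-dimethoxyphenoxy)benzaldehyde
Conditions: K2CO3, DMF, 130 °C
Reagents that add atoms: none
Why: Nucleophilic aromatic substitution (SNAr), in which the ortho-formyl group activates the C–F bond toward the phenoxide of 2 while the aryl bromide is inert under these metal-free conditions.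

Step 3
Reactants: 5 3-hydroxy-4,5-dimethoxybenzaldehyde
Product: 6 5-(hydroxymethyl)-2,3-dimethoxyphenol
Conditions: NaBH4, MeOH, 0 °C
Reagents that add atoms: none
Why: Borohydride reduction of an aryl aldehyde to the benzylic alcohol, for which the phenol needs no protection.

Step 4
Reactants: 6 5-(hydroxymethyl)-2,3-dimethoxyphenol
Product: 7 (3-hydroxy-4,5-dimethoxybenzyl)triphenylphosphonium bromide
Conditions: PPh3·HBr, MeCN, reflux
Reagents that add atoms: triphenylphosphine hydrobromide, Br.c1ccc(cc1)P(c1ccccc1)c1ccccc1
Why: Direct phosphonium salt formation from an electron-rich benzylic alcohol, an acid-promoted substitution through the benzylic cation stabilized by the para-methoxy group, which avoids a separate benzylic halide next to a free phenol.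

Step 5
Reactants: 7 (3-hydroxy-4,5-dimethoxybenzyl)triphenylphosphonium bromide; 4 2-(6-bromo-2,3-dimethoxyphenoxy)benzaldehyde
Product: 9 5-{2-[2-(6-bromo-2,3-dimethoxyphenoxy)phenyl]ethenyl}-2,3-dimethoxyphenol (E/Z mixture), via ylide phenoxide 8 (not isolated)
Conditions: KOt-Bu (2.2 equiv), THF, 0 °C; then 4, 0 °C to rt; 1 M HCl quench
Reagents that add atoms: none
Why: Wittig olefination of the non-enolizable aldehyde 4 with a semi-stabilized benzylic ylide, using two equivalents of base because the phenol is deprotonated first; the E/Z mixture is of no consequence since the alkene is reduced next.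

Step 6
Reactants: 9 5-{2-[2-(6-bromo-2,3-dimethoxyphenoxy)phenyl]ethenyl}-2,3-dimethoxyphenol
Product: 10 5-{2-[2-(6-bromo-2,3-dimethoxyphenoxy)phenyl]ethyl}-2,3-dimethoxyphenol
Conditions: TsNHNH2, NaOAc, DME/H2O, reflux
Reagents that add atoms: none
Why: Diimide reduction, in which diimide generated by thermolysis of tosylhydrazide transfers H2 to the stilbene C=C in a concerted syn fashion and, unlike hydrogenation over palladium, should leave the aryl C–Br bond untouched.

Step 7
Reactants: 10 5-{2-[2-(6-bromo-2,3-dimethoxyphenoxy)phenyl]ethyl}-2,3-dimethoxyphenol; 11 4-vinylphenylboronic acid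
Product: 12 1-bromo-2-(2-{2-[3-(4-ethenylphenoxy)-4,5-dimethoxyphenyl]ethyl}phenoxy)-3,4-dimethoxybenzene
Conditions: Cu(OAc)2 (20 mol %), pyridine, 4 Å molecular sieves, CH2Cl2, O2 (1 atm), rt
Reagents that add atoms: none
Why: Chan–Lam oxidative C–O coupling of the phenol with the arylboronic acid under divalent copper catalysis at room temperature installs ring B with its vinyl group already in place and should tolerate both the aryl bromide and the styrene.

Step 8
Reactants: 12 1-bromo-2-(2-{2-[3-(4-ethenylphenoxy)-4,5-dimethoxyphenyl]ethyl}phenoxy)-3,4-dimethoxybenzene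
Product: 14 tetra-O-methyl ether of the target macrocycle, via alkyl-9-BBN borane 13 (not isolated)
Conditions: 9-BBN (1.5 equiv), THF, 0 °C to rt; then H2O; then slow addition (syringe pump) to Pd(OAc)2 (10 mol %), SPhos (20 mol %), K3PO4 (3 equiv), THF/H2O, 65 °C, final concentration 2 mM
Reagents that add atoms: none
Why: 9-BBN adds across the only alkene of 12 with boron on the terminal carbon (anti-Markovnikov) to give primary alkylborane 13; base then forms the borate, the zerovalent palladium–SPhos catalyst inserts into the ring C C–Br bond, the primary alkyl group is transferred to palladium and reductive elimination joins the side-chain CH2 to ring C. The closest known reaction type is the B-alkyl Suzuki–Miyaura macrocyclization, a polarity-reversed union in which the formerly electrophilic styrene terminus acts as the nucleophile. The 17-membered ring is closed end to end by intramolecular C(sp3)–C(sp2) cross-coupling: transmetalation gives an 18-membered palladacycle that contracts on reductive elimination. No stereocentre is formed. The step needs terminal regioselectivity in the hydroboration, which the bulk of 9-BBN and the para-aryloxy donor secure, and ring closure over oligomerization, which slow addition to about 2 mM and the two ortho-linked turns at rings C and D favour. It also needs coupling faster than β-hydride elimination or protodeboronation, which the electron-rich, bulky SPhos ligand secures by speeding oxidative addition into the hindered electron-rich aryl bromide and reductive elimination.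

Step 9
Reactants: 14 tetra-O-methyl ether of the target macrocycle
Product: 15 target macrocyclic bis(bibenzyl) tetraphenol (CNP0114693.0)
Conditions: BBr3 (excess), CH2Cl2, −78 °C to rt; then H2O
Reagents that add atoms: none
Why: Lewis-acid ether cleavage (BBr3 demethylation) removes the four aryl methyl ethers by bromide attack on the O-methyl carbons, while the diaryl ethers, which carry no sp3 carbon on oxygen, and the bibenzyl bridges should be inert.

Compound list
1 | 2,3-dimethoxyphenol | COc1cccc(O)c1OC | starting material
2 | 6-bromo-2,3-dimethoxyphenol | COc1ccc(Br)c(O)c1OC | intermediate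
3 | 2-fluorobenzaldehyde | O=Cc1ccccc1F | starting material
4 | 2-(6-bromo-2,3-dimethoxyphenoxy)benzaldehyde | COc1ccc(Br)c(Oc2ccccc2C=O)c1OC | intermediate
5 | 3-hydroxy-4,5-dimethoxybenzaldehyde | COc1cc(C=O)cc(O)c1OC | starting material
6 | 5-(hydroxymethyl)-2,3-dimethoxyphenol | COc1cc(CO)cc(O)c1OC | intermediate
7 | (3-hydroxy-4,5-dimethoxybenzyl)triphenylphosphonium bromide | COc1cc(C[P+](c2ccccc2)(c2ccccc2)c2ccccc2)cc(O)c1OC.[Br-] | intermediate
8 | potassium 2,3-dimethoxy-5-[(triphenyl-λ5-phosphanylidene)methyl]phenolate (ylide phenoxide, not isolated) | COc1cc(C=P(c2ccccc2)(c2ccccc2)c2ccccc2)cc([O-])c1OC.[K+] | intermediate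
9 | 5-{2-[2-(6-bromo-2,3-dimethoxyphenoxy)phenyl]ethenyl}-2,3-dimethoxyphenol (E/Z mixture, drawn without alkene geometry) | COc1cc(C=Cc2ccccc2Oc2c(Br)ccc(OC)c2OC)cc(O)c1OC | intermediate
10 | 5-{2-[2-(6-bromo-2,3-dimethoxyphenoxy)phenyl]ethyl}-2,3-dimethoxyphenol | COc1cc(CCc2ccccc2Oc2c(Br)ccc(OC)c2OC)cc(O)c1OC | intermediate
11 | 4-vinylphenylboronic acid | C=Cc1ccc(B(O)O)cc1 | starting material
12 | 1-bromo-2-(2-{2-[3-(4-ethenylphenoxy)-4,5-dimethoxyphenyl]ethyl}phenoxy)-3,4-dimethoxybenzene | COc1cc(CCc2ccccc2Oc2c(Br)ccc(OC)c2OC)cc(Oc2ccc(C=C)cc2)c1OC | intermediate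
13 | 9-{2-[4-(5-{2-[2-(6-bromo-2,3-dimethoxyphenoxy)phenyl]ethyl}-2,3-dimethoxyphenoxy)phenyl]ethyl}-9-borabicyclo[3.3.1]nonane (not isolated) | COc1cc(CCc2ccccc2Oc2c(Br)ccc(OC)c2OC)cc(Oc2ccc(CCB3C4CCCC3CCC4)cc2)c1OC | intermediate
14 | tetra-O-methyl ether of the target macrocycle (17-membered ring, four OMe groups on rings A and C) | COc1cc2cc(c1OC)Oc1ccc(cc1)CCc1ccc(OC)c(OC)c1Oc1ccccc1CC2 | intermediate
15 | target macrocyclic bis(bibenzyl) tetraphenol (CNP0114693.0) | Oc1cc2cc(c1O)Oc1ccc(cc1)CCc1ccc(O)c(O)c1Oc1ccccc1CC2 | target

Total step count: 9. Longest linear sequence: 7 steps (steps 1, 2, 5, 6, 7, 8 and 9, from compound 1).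

Steps most likely to fail

1. Step 8. Intermolecular coupling to oligomers, and loss of the alkylborane by protodeboronation or β-hydride elimination, may outrun the slow oxidative addition into the hindered, electron-rich C–Br bond. The fallback sets out from 12 and comes back to the route at 14. An intramolecular Heck reaction of 12 itself (Pd(OAc)2, P(o-tol)3, K2CO3, n-Bu4NBr, DMF, 110 °C, slow addition, high dilution) arylates the terminal vinyl carbon with the ring C bromide and needs no organometallic nucleophile. It should give the macrocyclic (E)-stilbene tetramethyl ether F1. Hydrogenation (H2, Pd/C, EtOAc, rt), now safe because no C–Br bond is left, should then reduce the new alkene to 14.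

2. Step 7. Protodeboronation and oxidative homocoupling of the boronic acid, or copper-induced polymerization of the styrene unit, may outpace C–O bond formation at the ortho-methoxy phenol. The fallback sets out from 10 and comes back at 12. SNAr of 10 on 4-fluorobenzaldehyde (K2CO3, DMF, 120 °C) should give 4-(5-{2-[2-(6-bromo-2,3-dimethoxyphenoxy)phenyl]ethyl}-2,3-dimethoxyphenoxy)benzaldehyde F2. Wittig methylenation (Ph3PCH3Br, KOt-Bu, THF, 0 °C) then converts the formyl group into the vinyl group of 12.

3. Step 1. Bromination para to the hydroxyl group, or double bromination, may compete with the wanted ortho attack. The fallback sets out from 1 and comes back at 2. Protection (MOMCl, i-Pr2NEt, CH2Cl2) should give 1,2-dimethoxy-3-(methoxymethoxy)benzene F3. Directed ortho-lithiation (n-BuLi, THF, 0 °C), in which the OMOM group outranks OMe as directing group, followed by BrCCl2CCl2Br at −78 °C should give 1-bromo-3,4-dimethoxy-2-(methoxymethoxy)benzene F4. Acetal cleavage (HCl, MeOH, 50 °C) then gives 2 with the bromine position fixed by the lithiation.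

Further compounds
F1 | step 8 | macrocyclic (E)-stilbene tetramethyl ether (14 with an E-CH=CH bridge between rings B and C) | COc1cc2cc(c1OC)Oc1ccc(cc1)/C=C/c1ccc(OC)c(OC)c1Oc1ccccc1CC2
F2 | step 7 | 4-(5-{2-[2-(6-bromo-2,3-dimethoxyphenoxy)phenyl]ethyl}-2,3-dimethoxyphenoxy)benzaldehyde | COc1cc(CCc2ccccc2Oc2c(Br)ccc(OC)c2OC)cc(Oc2ccc(C=O)cc2)c1OC
F3 | step 1 | 1,2-dimethoxy-3-(methoxymethoxy)benzene | COCOc1cccc(OC)c1OC
F4 | step 1 | 1-bromo-3,4-dimethoxy-2-(methoxymethoxy)benzene | COCOc1c(Br)ccc(OC)c1OC
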